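**Retrosynthetic overview**

1. Kanzonol E ⇐ its 7‑O‑MOM ether ⇐ ring D annulation. The C2–C3 and C4–C4a bonds of the 2,2‑dimethylpyran ring D (O1, C2(Me)2, C3, C4, C4a = C3' and C8a = C4' of ring B) are made together from a 4'‑O‑CMe2‑CO2‑N(phthaloyl) flavone and acetylene by a photoredox decarboxylative radical [4+2] annulation.
2. Enabling feature: O1 of ring D joins the gem‑dimethyl carbon C2 to C4' of the 1,4‑disubstituted ring B. The oxygen makes a tertiary, nucleophilic radical at C2 available from a fibrate‑type acid, and the ortho carbons C3' and C5' of ring B are identical, so the closing bond has only one place to go.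
3. The flavone (ring C) comes from a 2'‑hydroxychalcone by iodine/DMSO oxidative cyclisation, the chalcone from a Claisen–Schmidt condensation of the ring A ketone with the ring B aldehyde.
4. Ring A: 2,4‑dihydroxyacetophenone, C‑prenylated at C5, 4‑OH as MOM ether. Ring B: 4‑hydroxybenzaldehyde O‑alkylated with ethyl 2‑bromo‑2‑methylpropanoate, which brings O1–C2 and both methyl groups.
5. Ring order: rings A and B are bought, ring C is closed in step 5, ring D in step 7.

Key step: step 7

Assumption: acetylene gas (cylinder, or generated from CaC2 and water) is taken as a commercial starting material; the flavanone 10 is racemic and its stereocentre disappears in the same step.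

**Route**

Step 1
Reactants: 1 4-hydroxybenzaldehyde; 2 ethyl 2-bromo-2-methylpropanoate
Product: 4 2-(4-formylphenoxy)-2-methylpropanoic acid, via ethyl 2-(4-formylphenoxy)-2-methylpropanoate 3 (not isolated)
Conditions: K2CO3, DMF, 80 °C; then NaOH, EtOH–H2O, 50 °C; then 1 M HCl, 0 °C
Reagents that add atoms: sodium hydroxide, [Na+].[OH-] (its oxygen becomes the carboxyl OH)
Why: Williamson O‑alkylation of the phenoxide with the tertiary α‑bromo ester (the standard fibrate construction) followed by saponification in the same flask, the aldehyde having no α‑hydrogen and tolerating dilute hydroxide.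

Step 2
Reactants: 5 1-(2,4-dihydroxyphenyl)ethanone; 6 2-methylbut-3-en-2-ol
Product: 7 1-[2,4-dihydroxy-5-(3-methylbut-2-en-1-yl)phenyl]ethanone
Conditions: BF3·OEt2 (0.5 equiv), dioxane, rt
Reagents that add atoms: none
Why: Friedel–Crafts C‑prenylation by the dimethylallyl cation released from the tertiary allylic alcohol; C5 (para to the chelated 2‑OH, ortho to the 4‑OH) is the preferred site for this ketone, and the C3 isomer and over‑alkylated material should be removable by chromatography.

Step 3
Reactants: 7 1-[2,4-dihydroxy-5-(3-methylbut-2-en-1-yl)phenyl]ethanone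
Product: 8 1-[2-hydroxy-4-(methoxymethoxy)-5-(3-methylbut-2-en-1-yl)phenyl]ethanone
Conditions: MOMCl (1.1 equiv), K2CO3, acetone, 0 °C to rt
Reagents that add atoms: chloromethyl methyl ether, COCCl
Why: Williamson etherification that should touch only the free 4‑OH, because the 2‑OH is locked in a hydrogen bond to the acetyl carbonyl.

Step 4
Reactants: 8 1-[2-hydroxy-4-(methoxymethoxy)-5-(3-methylbut-2-en-1-yl)phenyl]ethanone; 4 2-(4-formylphenoxy)-2-methylpropanoic acid
Product: 9 2-[4-[(1E)-3-[2-hydroxy-4-(methoxymethoxy)-5-(3-methylbut-2-en-1-yl)phenyl]-3-oxoprop-1-en-1-yl]phenoxy]-2-methylpropanoic acid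
Conditions: KOH (aq, excess), EtOH, rt; then 1 M HCl to pH 4, 0 °C
Reagents that add atoms: none
Why: Claisen–Schmidt condensation of the methyl ketone enolate with the non‑enolisable aldehyde, E1cB dehydration giving the (E)‑enone, with the carboxylate and the MOM ether inert to hydroxide.

Step 5
Reactants: 9 2-[4-[(1E)-3-[2-hydroxy-4-(methoxymethoxy)-5-(3-methylbut-2-en-1-yl)phenyl]-3-oxoprop-1-en-1-yl]phenoxy]-2-methylpropanoic acid
Product: 11 2-[4-[7-(methoxymethoxy)-6-(3-methylbut-2-en-1-yl)-4-oxo-4H-chromen-2-yl]phenoxy]-2-methylpropanoic acid, via flavanone acid 10 (not isolated)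
Conditions: I2 (10 mol%), DMSO, 130 °C
Reagents that add atoms: none
Why: Iodine‑catalysed oxidative cyclisation of a 2'‑hydroxychalcone (oxa‑Michael closure of ring C, α‑iodination and loss of HI, DMSO reoxidising HI to I2), the MOM ether on the 7‑oxygen keeping the neighbouring prenyl group from cyclising.

Step 6
Reactants: 11 2-[4-[7-(methoxymethoxy)-6-(3-methylbut-2-en-1-yl)-4-oxo-4H-chromen-2-yl]phenoxy]-2-methylpropanoic acid
Product: 12 1,3-dioxoisoindolin-2-yl 2-[4-[7-(methoxymethoxy)-6-(3-methylbut-2-en-1-yl)-4-oxo-4H-chromen-2-yl]phenoxy]-2-methylpropanoate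
Conditions: N-hydroxyphthalimide, DIC, DMAP (cat.), CH2Cl2, rt
Reagents that add atoms: N-hydroxyphthalimide, O=C1c2ccccc2C(=O)N1O
Why: Steglich‑type carbodiimide esterification, which should convert the hindered tertiary acid into its redox‑active N‑acyloxyphthalimide without affecting the flavone, MOM or prenyl groups.

Step 7
Reactants: 12 1,3-dioxoisoindolin-2-yl 2-[4-[7-(methoxymethoxy)-6-(3-methylbut-2-en-1-yl)-4-oxo-4H-chromen-2-yl]phenoxy]-2-methylpropanoate; 13 acetylene
Product: 14 2-(2,2-dimethyl-2H-chromen-6-yl)-7-(methoxymethoxy)-6-(3-methylbut-2-en-1-yl)-4H-chromen-4-one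
Conditions: acetylene (1 atm), fac-Ir(ppy)3 (ppy = 2-phenylpyridinato, 1 mol%), MeCN (degassed), blue LEDs (450 nm), rt
Reagents that add atoms: none
Why: Proposed new method: photoexcited fac-Ir(ppy)3 transfers one electron to the N‑acyloxyphthalimide, which loses phthalimide anion and CO2 to give the tertiary α‑aryloxy radical at C2 of ring D; this nucleophilic radical adds to acetylene (C2–C3 bond), the σ‑vinyl radical attacks the ortho carbon C3' of ring B (C4–C4a bond), and the cyclohexadienyl radical is oxidised by tetravalent iridium and deprotonated by phthalimide anion, so the process is redox‑neutral and returns trivalent iridium. The closest known reaction types are the photoredox (4+2) radical annulation of N‑acyloxyphthalimides of aryloxyacetic acids with electron‑poor alkenes to chromans, the radical cyclisation of aryl propargyl ethers to 2H‑chromenes through the same vinyl‑radical ortho attack, and the free‑radical addition of α‑oxyalkyl radicals to acetylene; using acetylene as the two‑carbon partner to reach a 3,4‑unsubstituted 2H‑chromene is the untested part. Ring D closes as a six‑membered ring by intramolecular homolytic aromatic substitution (6‑exo attack on the C3'=C2' bond of ring B, then rearomatisation), the cis geometry being reached because σ‑vinyl radicals invert rapidly. No stereocentre is formed. The step needs ortho attack instead of ipso (spiro, five‑membered) attack, one acetylene per radical, and inertness of the prenyl and chromone olefins: the 1,4‑disubstitution of ring B makes C3' and C5' identical, the gem‑dimethyl group favours closure over a second intermolecular addition, and the electron‑rich trisubstituted prenyl olefin and the fully substituted C2 of the chromone are mismatched in polarity and bulk with a nucleophilic tertiary radical generated far from both.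

Step 8
Reactants: 14 2-(2,2-dimethyl-2H-chromen-6-yl)-7-(methoxymethoxy)-6-(3-methylbut-2-en-1-yl)-4H-chromen-4-one
Product: 15 Kanzonol E
Conditions: 3 M aq HCl, MeOH, 50 °C
Reagents that add atoms: none
Why: Acid‑catalysed acetal exchange transfers the methoxymethyl group to methanol, and the 2,2‑dimethylchromene and prenyl olefins should tolerate brief dilute methanolic HCl.

**Compound list**

1 | 4-hydroxybenzaldehyde | O=Cc1ccc(O)cc1 | starting material
2 | ethyl 2-bromo-2-methylpropanoate | CCOC(=O)C(C)(C)Br | starting material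
3 | ethyl 2-(4-formylphenoxy)-2-methylpropanoate | CCOC(=O)C(C)(C)Oc1ccc(C=O)cc1 | intermediate
4 | 2-(4-formylphenoxy)-2-methylpropanoic acid | CC(C)(Oc1ccc(C=O)cc1)C(=O)O | intermediate
5 | 1-(2,4-dihydroxyphenyl)ethanone (2,4-dihydroxyacetophenone) | CC(=O)c1ccc(O)cc1O | starting material
6 | 2-methylbut-3-en-2-ol | CC(C)(O)C=C | starting material
7 | 1-[2,4-dihydroxy-5-(3-methylbut-2-en-1-yl)phenyl]ethanone | CC(=O)c1cc(CC=C(C)C)c(O)cc1O | intermediate
8 | 1-[2-hydroxy-4-(methoxymethoxy)-5-(3-methylbut-2-en-1-yl)phenyl]ethanone | CC(=O)c1cc(CC=C(C)C)c(OCOC)cc1O | intermediate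
9 | 2-[4-[(1E)-3-[2-hydroxy-4-(methoxymethoxy)-5-(3-methylbut-2-en-1-yl)phenyl]-3-oxoprop-1-en-1-yl]phenoxy]-2-methylpropanoic acid | CC(C)=CCc1cc(C(=O)/C=C/c2ccc(OC(C)(C)C(=O)O)cc2)c(O)cc1OCOC | intermediate
10 | 2-[4-[7-(methoxymethoxy)-6-(3-methylbut-2-en-1-yl)-4-oxo-3,4-dihydro-2H-chromen-2-yl]phenoxy]-2-methylpropanoic acid (flavanone acid, racemic) | CC(C)=CCc1cc2C(=O)CC(c3ccc(OC(C)(C)C(=O)O)cc3)Oc2cc1OCOC | intermediate
11 | 2-[4-[7-(methoxymethoxy)-6-(3-methylbut-2-en-1-yl)-4-oxo-4H-chromen-2-yl]phenoxy]-2-methylpropanoic acid | CC(C)=CCc1cc2c(=O)cc(-c3ccc(OC(C)(C)C(=O)O)cc3)oc2cc1OCOC | intermediate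
12 | 1,3-dioxoisoindolin-2-yl 2-[4-[7-(methoxymethoxy)-6-(3-methylbut-2-en-1-yl)-4-oxo-4H-chromen-2-yl]phenoxy]-2-methylpropanoate | CC(C)=CCc1cc2c(=O)cc(-c3ccc(OC(C)(C)C(=O)ON4C(=O)c5ccccc5C4=O)cc3)oc2cc1OCOC | intermediate
13 | acetylene (ethyne) | C#C | starting material
14 | 2-(2,2-dimethyl-2H-chromen-6-yl)-7-(methoxymethoxy)-6-(3-methylbut-2-en-1-yl)-4H-chromen-4-one | CC(C)=CCc1cc2c(=O)cc(-c3ccc4c(c3)C=CC(C)(C)O4)oc2cc1OCOC | intermediate
15 | Kanzonol E, 2-(2,2-dimethyl-2H-chromen-6-yl)-7-hydroxy-6-(3-methylbut-2-en-1-yl)-4H-chromen-4-one | CC(C)=CCc1cc2c(=O)cc(-c3ccc4c(c3)C=CC(C)(C)O4)oc2cc1O | target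

**Step count and risks**

Total step count: 8. Longest linear sequence: 7 steps (steps 2, 3, 4, 5, 6, 7, 8 from compound 5); step 1 is a one‑step branch.

Steps most likely to fail:

1. Step 7 (proposed new method).
   - What may go wrong: capture of the tertiary α‑aryloxy radical by acetylene may be slow, so that its oxidation to an oxocarbenium ion with loss of the side chain takes over. The vinyl radical may abstract hydrogen from the medium before it closes the ring, or it may attack the ipso carbon and start an aryl migration.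
   - Fallback (known chemistry, from 11 back to 14): photoredox decarboxylative alkynylation of acid 11 with 1-[(triisopropylsilyl)ethynyl]-1,2-benziodoxol-3(1H)-one (Ir[dF(CF3)ppy]2(dtbbpy)PF6, CsO2CPh, 1,2-dichloroethane, blue LEDs) should give the silyl‑capped propargyl ether 7-(methoxymethoxy)-2-[4-[[2-methyl-4-(triisopropylsilyl)but-3-yn-2-yl]oxy]phenyl]-6-(3-methylbut-2-en-1-yl)-4H-chromen-4-one F1. Bu4NF in THF should then free the terminal alkyne 7-(methoxymethoxy)-2-[4-[(2-methylbut-3-yn-2-yl)oxy]phenyl]-6-(3-methylbut-2-en-1-yl)-4H-chromen-4-one F2. Heating F2 in N,N-diethylaniline at about 190 °C (aryl propargyl ether Claisen rearrangement, 1,5‑hydrogen shift, oxa‑6π electrocyclisation) should close ring D and rejoin the route at compound 14.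

2. Step 5.
   - What may go wrong: at 130 °C electrophilic iodine or HI may add to the prenyl double bond, and the acid may remove the MOM group, after which the freed 7‑OH can cyclise onto the side chain.
   - Fallback (from 9 back to 11): the iodine chemistry is replaced by a two‑stage sequence. Chalcone 9 is closed with NaOAc in refluxing EtOH (oxa‑Michael addition) to the flavanone acid 10, which is isolated this time. Compound 10 is then dehydrogenated aerobically with Pd(O2CCF3)2 (10 mol%) in DMSO under O2 at 100 °C, which rejoins the route at compound 11. This fallback makes no compound outside the list (F0).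

3. Step 2.
   - What may go wrong: poor site selectivity of the Friedel–Crafts prenylation (C3 against C5, O‑alkylation, double alkylation) and acid‑induced ring closure of the product onto its own side chain.
   - Fallback (from 5 back to 8): the site is fixed by a halogen before the prenyl group is brought in. Ketone 5 is brominated with NBS in MeCN at 0 °C to 1-(5-bromo-2,4-dihydroxyphenyl)ethanone F3. The 4‑OH is protected (MOMCl, K2CO3, acetone) to give 1-[5-bromo-2-hydroxy-4-(methoxymethoxy)phenyl]ethanone F4. A Stille coupling of F4 with tributyl(3-methylbut-2-en-1-yl)stannane (Pd(PPh3)4, DMF, 90 °C) should deliver the linear prenyl arene and rejoin the route at compound 8.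

**Further compounds**

F1 | step 7 | 7-(methoxymethoxy)-2-[4-[[2-methyl-4-(triisopropylsilyl)but-3-yn-2-yl]oxy]phenyl]-6-(3-methylbut-2-en-1-yl)-4H-chromen-4-one | CC(C)=CCc1cc2c(=O)cc(-c3ccc(OC(C)(C)C#C[Si](C(C)C)(C(C)C)C(C)C)cc3)oc2cc1OCOC
F2 | step 7 | 7-(methoxymethoxy)-2-[4-[(2-methylbut-3-yn-2-yl)oxy]phenyl]-6-(3-methylbut-2-en-1-yl)-4H-chromen-4-one | CC(C)=CCc1cc2c(=O)cc(-c3ccc(OC(C)(C)C#C)cc3)oc2cc1OCOC
F0 | step 5 | none | none
F3 | step 2 | 1-(5-bromo-2,4-dihydroxyphenyl)ethanone | CC(=O)c1cc(Br)c(O)cc1O
F4 | step 2 | 1-[5-bromo-2-hydroxy-4-(methoxymethoxy)phenyl]ethanone | CC(=O)c1cc(Br)c(OCOC)cc1O
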